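**Plan**

- Retrosynthetic cuts: (i) the C–C bond between the 2H-pyrrole and the terminal pyrrole (cross-coupling at a lactam-derived triflate); (ii) the spiro C–N bond and the bond from the spiro carbon to C(OMe) (propiolate unit added to a lactone carbonyl, nitrogen from ammonia); (iii) the bond from pyran C4 to the end of the heptamethylene chain (radical macrocyclisation); (iv) the pyrrole–chain and pyrrole–C3 bonds (two cross-couplings); (v) the lactone C3=C4 bond (ring-closing metathesis).
- Forward order: dihydropyranone ring, then the pyrrole on C3, the C7 chain on the pyrrole, the twelve-membered ansa ring, the spiro methoxypyrrolinone ring, and last the terminal pyrrole.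
- Enabling feature: pyran atoms O1 and C2–C6 with the methyl group form a δ-lactone (C2, the later spiro carbon, as carbonyl) whose C3=C4 bond is an enoate. The ansa pyrrole sits on the α-carbon C3 and carries the seven-carbon chain whose terminal carbon has to bond to the β-carbon C4.
- Stereochemistry: C6 is bought with (S)-pent-4-en-2-ol; C4 is set by radical attack anti to the C6 methyl; C3 by base equilibration next to the lactone carbonyl; the spiro carbon by reversible, anomerically controlled acid spirocyclisation.

Key step: step 8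

Remark: pyranone locants are used throughout (O1; C2 = lactone carbonyl, later the spiro carbon; C3 bears the pyrrole; C4 the chain; C6 the methyl). Boc = tert-butoxycarbonyl.
Remark: C2 of 17–21 is a transient ketal centre that is erased in step 13; its configuration is of no consequence and is left open in the SMILES.

**Route**

Step 1
Reactants: 1 (S)-pent-4-en-2-ol; 2 acryloyl chloride
Product: 3 (S)-pent-4-en-2-yl acrylate
Conditions: Et3N, DMAP (cat.), CH2Cl2, 0 °C
Reagents that add atoms: none
Why: DMAP-catalysed O-acylation of the secondary alcohol by the acid chloride does not touch the carbinol centre, so the (S) configuration is carried over.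

Step 2
Reactants: 3 (S)-pent-4-en-2-yl acrylate
Product: 4 (S)-6-methyl-5,6-dihydro-2H-pyran-2-one
Conditions: Grubbs II (3 mol %), CH2Cl2 (0.02 M), 40 °C
Reagents that add atoms: none
Why: Ring-closing metathesis of an acrylate with a terminal alkene is the standard entry to α,β-unsaturated δ-lactones and closes the six-membered ring with loss of ethylene.

Step 3
Reactants: 4 (S)-6-methyl-5,6-dihydro-2H-pyran-2-one
Product: 5 (S)-3-iodo-6-methyl-5,6-dihydro-2H-pyran-2-one
Conditions: I2, pyridine/CH2Cl2 (1:1), 0 °C → rt
Reagents that add atoms: iodine, II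
Why: Pyridine-mediated α-iodination of an α,β-unsaturated carbonyl compound (conjugate addition of pyridine, iodination of the enolate, E1cB loss of pyridine) puts iodine on C3 and leaves C6 untouched.

Step 4
Reactants: 5 (S)-3-iodo-6-methyl-5,6-dihydro-2H-pyran-2-one; 6 (1-Boc-pyrrol-2-yl)boronic acid
Product: 7 (S)-3-(1-Boc-pyrrol-2-yl)-6-methyl-5,6-dihydro-2H-pyran-2-one
Conditions: Pd(PPh3)4 (5 mol %), Na2CO3 (2 M aq), DME, 70 °C
Reagents that add atoms: none
Why: Suzuki–Miyaura coupling of an α-iodo enoate with a 2-heteroarylboronic acid, in which oxidative addition to the vinyl C–I bond is fast and the Boc group slows protodeboronation of the pyrrole.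

Step 5
Reactants: 7 (S)-3-(1-Boc-pyrrol-2-yl)-6-methyl-5,6-dihydro-2H-pyran-2-one
Product: 8 (S)-3-(5-bromo-1-Boc-pyrrol-2-yl)-6-methyl-5,6-dihydro-2H-pyran-2-one
Conditions: NBS (1.05 equiv), THF, −78 → −20 °C
Reagents that add atoms: N-bromosuccinimide, O=C1CCC(=O)N1Br
Why: Electrophilic aromatic bromination of an N-Boc pyrrole goes to the free α-position (C5′), and the electron-poor enoate double bond does not react with NBS at low temperature.

Step 6
Reactants: 8 (S)-3-(5-bromo-1-Boc-pyrrol-2-yl)-6-methyl-5,6-dihydro-2H-pyran-2-one; 9 7-bromohept-1-ene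
Product: 11 (S)-3-[1-Boc-5-(7-bromoheptyl)pyrrol-2-yl]-6-methyl-5,6-dihydro-2H-pyran-2-one, via B-(7-bromoheptyl)-9-BBN 10 (not isolated)
Conditions: 9, 9-BBN, THF, 0 °C → rt; then 8, Pd(dppf)Cl2 (5 mol %), K3PO4 (3 M aq), DMF, 45 °C
Reagents that add atoms: none
Why: B-alkyl Suzuki–Miyaura coupling, in which 9-BBN hydroborates the terminal alkene anti-Markovnikov and Pd(dppf) transfers the primary alkyl group to the pyrrolyl bromide without inserting into the unactivated primary C–Br bond.

Step 7
Reactants: 11 (S)-3-[1-Boc-5-(7-bromoheptyl)pyrrol-2-yl]-6-methyl-5,6-dihydro-2H-pyran-2-one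
Product: 12 (S)-3-[1-Boc-5-(7-iodoheptyl)pyrrol-2-yl]-6-methyl-5,6-dihydro-2H-pyran-2-one
Conditions: NaI (5 equiv), acetone, 55 °C
Reagents that add atoms: sodium iodide, [Na+].[I-]
Why: Finkelstein halide exchange (SN2), driven by precipitation of NaBr, gives the iodide needed for fast and selective halogen abstraction.

Step 8
Reactants: 12 (S)-3-[1-Boc-5-(7-iodoheptyl)pyrrol-2-yl]-6-methyl-5,6-dihydro-2H-pyran-2-one
Product: 14 (3S,4S,6S) N-Boc ansa lactone, via C3-epimeric ansa lactone mixture 13 (not isolated)
Conditions: Bu3SnH (1.3 equiv) and AIBN (0.3 equiv) by syringe pump over 12 h, degassed PhH (2 mM), 80 °C; then DBU (0.5 equiv), rt, same flask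
Reagents that add atoms: none
Why: Bu3Sn• abstracts iodine from 12 and the nucleophilic primary radical adds to the electron-poor β-carbon C4 of the enoate, the adduct radical at C3 (stabilised by the lactone carbonyl and the pyrrole) then taking hydrogen from Bu3SnH to carry the chain. The closest known reaction type is the tin-hydride-mediated Giese-type endo macrocyclisation of ω-iodoalkyl enoates and enones. The twelve-membered ansa ring closes in the 12-endo-trig mode. C4 is controlled by the C6 methyl group: the radical attacks axially on the half-chair of the dihydropyranone, anti to the pseudo-equatorial methyl, so the chain ends trans to it. C3 is not fixed reliably by the hydrogen transfer (delivery anti to the new axial C–C bond would give the 3,4-cis lactone), so DBU is added before work-up to equilibrate the acidic C3–H through the enolate towards the 3,4-trans lactone, the only epimer that can hold both ansa bonds equatorial; any cis epimer left is separated and returned to DBU. The step needs ring closure to outrun hydrogen transfer to the open-chain radical and intermolecular addition, which 2 mM dilution, slow addition of the stannane, the doubly activated acceptor and the anchoring of the chain on the α-carbon next to C4 are meant to secure.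

Step 9
Reactants: 14 (3S,4S,6S) N-Boc ansa lactone; 15 methyl propiolate
Product: 17 N-Boc ansa lactol bearing the methyl propiolate unit on C2, via lithium methyl propiolate 16 (not isolated)
Conditions: 15 (3 equiv), LiHMDS, THF, −78 °C; then 14, −78 °C; AcOH quench at −78 °C
Reagents that add atoms: none
Why: 1,2-Addition of a lithium acetylide to a δ-lactone stops at the lithium hemiketalate at −78 °C, and the weakly basic propiolate anion should add to the carbonyl faster than it removes C3–H, so protonation gives the lactol with C3 intact.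

Step 10
Reactants: 17 N-Boc ansa lactol
Product: 18 N-Boc ansa methyl ketal ynoate
Conditions: CSA (10 mol %), MeOH, rt
Reagents that add atoms: methanol, CO
Why: Fischer-type acid-catalysed ketalisation of the lactol through the cyclic oxocarbenium ion locks C2 as the mixed methyl ketal, so that only the ester activates the alkyne and base can no longer reverse the acetylide addition.

Step 11
Reactants: 18 N-Boc ansa methyl ketal ynoate
Product: 20 N–H (E)-β-methoxyacrylate ketal, via N-Boc methoxyacrylate ketal 19 (not isolated)
Conditions: NaOMe (2 equiv), MeOH/THF, 0 → 40 °C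
Reagents that add atoms: methanol, CO (delivered as sodium methoxide, [Na+].[O-]C)
Why: Oxa-Michael addition of methoxide to the ynoate at the carbon β to the ester should give, after equilibration, the (E)-β-methoxyacrylate with the ester cis to the ketal carbon, and the same methoxide then removes the pyrrole N-Boc group by transacylation, at a stage where the alkyne that a free pyrrole nitrogen could attack is already consumed.

Step 12
Reactants: 20 N–H (E)-β-methoxyacrylate ketal
Product: 21 (E)-β-methoxyacrylamide ketal
Conditions: NH3 (7 M in MeOH), sealed tube, 60 °C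
Reagents that add atoms: ammonia, N
Why: Ammonolysis of the methyl ester gives the primary amide, and the β-carbon of the enol ether is shielded by the adjacent fully substituted ketal carbon, so addition–elimination there should not compete.

Step 13
Reactants: 21 (E)-β-methoxyacrylamide ketal
Product: 22 (2R,3S,4S,6S) spiro lactam
Conditions: CSA (20 mol %), CH2Cl2, 4 Å MS, rt
Reagents that add atoms: none
Why: Acid-catalysed spiro-amidation (N,O-ketal exchange): the methyl ketal ionises to the cyclic oxocarbenium ion, the cis-disposed amide nitrogen captures it in a 5-exo closure, and because the closure is reversible the spiro centre should settle under thermodynamic control with the C–N bond axial (anomeric effect) and the methoxyvinyl carbon equatorial on the chair that keeps both ansa bonds equatorial, i.e. nitrogen cis to the C3 pyrrole (2R).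

Step 14
Reactants: 22 (2R,3S,4S,6S) spiro lactam
Product: 23 spiro imidoyl triflate
Conditions: Tf2O (1.2 equiv), 2,6-di-tert-butyl-4-methylpyridine, CH2Cl2, −78 → 0 °C; used crude
Reagents that add atoms: trifluoromethanesulfonic anhydride, O=S(=O)(OS(=O)(=O)C(F)(F)F)C(F)(F)F
Why: O-Sulfonylation of a secondary lactam to the imidoyl triflate is established for 4-methoxy-3-pyrrolin-2-ones bearing a free pyrrole N–H, and the hindered base and low temperature should protect the electron-rich ansa pyrrole and the acid-labile N,O-ketal.

Step 15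
Reactants: 23 spiro imidoyl triflate; 6 (1-Boc-pyrrol-2-yl)boronic acid
Product: 25 premarineosin A, via N-Boc-premarineosin A 24 (not isolated)
Conditions: Pd(PPh3)4 (10 mol %), K2CO3 (aq), dioxane, 85 °C; then NaOMe, MeOH, rt
Reagents that add atoms: none
Why: Suzuki–Miyaura coupling of the imidoyl (2H-pyrrol-5-yl) triflate with the pyrrol-2-ylboronic acid forms the bipyrrole C–C bond, and methoxide transacylation then removes the Boc group without touching the base-stable spiro N,O-ketal.

**Compound list**

1 | (S)-pent-4-en-2-ol | C[C@H](O)CC=C | starting material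
2 | acryloyl chloride | C=CC(=O)Cl | starting material
3 | (S)-pent-4-en-2-yl acrylate | C=CC(=O)O[C@@H](C)CC=C | intermediate
4 | (S)-6-methyl-5,6-dihydro-2H-pyran-2-one [(S)-parasorbic acid] | O=C1O[C@@H](C)CC=C1 | intermediate
5 | (S)-3-iodo-6-methyl-5,6-dihydro-2H-pyran-2-one | O=C1O[C@@H](C)CC=C1I | intermediate
6 | (1-Boc-pyrrol-2-yl)boronic acid | OB(O)c1cccn1C(=O)OC(C)(C)C | starting material
7 | (S)-3-(1-Boc-pyrrol-2-yl)-6-methyl-5,6-dihydro-2H-pyran-2-one | O=C1O[C@@H](C)CC=C1c2cccn2C(=O)OC(C)(C)C | intermediate
8 | (S)-3-(5-bromo-1-Boc-pyrrol-2-yl)-6-methyl-5,6-dihydro-2H-pyran-2-one | O=C1O[C@@H](C)CC=C1c2ccc(Br)n2C(=O)OC(C)(C)C | intermediate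
9 | 7-bromohept-1-ene | C=CCCCCCBr | starting material
10 | B-(7-bromoheptyl)-9-borabicyclo[3.3.1]nonane | BrCCCCCCCB1C2CCCC1CCC2 | intermediate
11 | (S)-3-[1-Boc-5-(7-bromoheptyl)pyrrol-2-yl]-6-methyl-5,6-dihydro-2H-pyran-2-one | O=C1O[C@@H](C)CC=C1c2ccc(CCCCCCCBr)n2C(=O)OC(C)(C)C | intermediate
12 | (S)-3-[1-Boc-5-(7-iodoheptyl)pyrrol-2-yl]-6-methyl-5,6-dihydro-2H-pyran-2-one | O=C1O[C@@H](C)CC=C1c2ccc(CCCCCCCI)n2C(=O)OC(C)(C)C | intermediate
13 | N-Boc ansa lactone as formed, mixture of C3 epimers (4S,6S; heptamethylene bridge from C4 to pyrrole C5′, pyrrole C2′ on C3) | O=C2O[C@@H](C)C[C@@H]1CCCCCCCc3ccc(n3C(=O)OC(C)(C)C)C12 | intermediate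
14 | (3S,4S,6S) N-Boc ansa lactone (chain on C4 trans to the C6 methyl, pyrrole on C3 trans to the chain) | O=C2O[C@@H](C)C[C@@H]1CCCCCCCc3ccc(n3C(=O)OC(C)(C)C)[C@H]12 | intermediate
15 | methyl propiolate | C#CC(=O)OC | starting material
16 | lithium methyl propiolate (methyl 3-lithioprop-2-ynoate) | [Li]C#CC(=O)OC | intermediate
17 | N-Boc ansa lactol: 14 with C2 bearing OH and the C≡C–CO2Me group (3S,4S,6S; C2 anomers) | COC(=O)C#CC2(O)O[C@@H](C)C[C@@H]1CCCCCCCc3ccc(n3C(=O)OC(C)(C)C)[C@H]12 | intermediate
18 | N-Boc ansa methyl ketal ynoate (C2–OMe in place of C2–OH) | COC(=O)C#CC2(OC)O[C@@H](C)C[C@@H]1CCCCCCCc3ccc(n3C(=O)OC(C)(C)C)[C@H]12 | intermediate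
19 | N-Boc ketal with methyl (E)-3-methoxyacrylate on C2 (ester cis to C2) | COC(=O)\C=C(OC)/C2(OC)O[C@@H](C)C[C@@H]1CCCCCCCc3ccc(n3C(=O)OC(C)(C)C)[C@H]12 | intermediate
20 | N–H ketal with methyl (E)-3-methoxyacrylate on C2 | COC(=O)\C=C(OC)/C2(OC)O[C@@H](C)C[C@@H]1CCCCCCCc3ccc([nH]3)[C@H]12 | intermediate
21 | N–H ketal with (E)-3-methoxyacrylamide on C2 | NC(=O)\C=C(OC)/C2(OC)O[C@@H](C)C[C@@H]1CCCCCCCc3ccc([nH]3)[C@H]12 | intermediate
22 | (2R,3S,4S,6S) spiro lactam: pyran C2 spiro-fused as C5 of a 4-methoxy-1,5-dihydro-2H-pyrrol-2-one, N cis to the C3 pyrrole | COC1=CC(=O)N[C@]12O[C@@H](C)C[C@@H]1CCCCCCCc3ccc([nH]3)[C@H]12 | intermediate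
23 | spiro imidoyl triflate (3-methoxy-5-triflyloxy-2H-pyrrole, spiro at C2) | COC1=CC(OS(=O)(=O)C(F)(F)F)=N[C@]12O[C@@H](C)C[C@@H]1CCCCCCCc3ccc([nH]3)[C@H]12 | intermediate
24 | N-Boc-premarineosin A (Boc on the terminal pyrrole) | COC1=CC(c2cccn2C(=O)OC(C)(C)C)=N[C@]12O[C@@H](C)C[C@@H]1CCCCCCCc3ccc([nH]3)[C@H]12 | intermediate
25 | premarineosin A | COC1=CC(c2ccc[nH]2)=N[C@]12O[C@@H](C)C[C@@H]1CCCCCCCc3ccc([nH]3)[C@H]12 | target

**Step count and risks**

Total: 15 steps. Longest linear sequence: 15 steps (from 1; compounds 2, 6, 9 and 15 enter directly).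

The three steps most likely to fail are steps 8, 9 and 14.

Step 8. Hydrogen transfer to the primary radical may outrun ring closure (C–I reduced to C–H), intermolecular addition may give oligomers, or the C3 equilibrium may not favour the trans lactone. The fallback closes the ansa ring by olefin metathesis and makes the C4–C bond intermolecularly. It sets out from 8: Negishi coupling with pent-4-enylzinc bromide [Pd(PPh3)4, THF, 50 °C] should give the pentenylpyrrole lactone F1. Copper-catalysed conjugate addition of but-3-enylmagnesium bromide (CuBr·SMe2, TMSCl, THF, −78 °C; attack anti to the C6 methyl), followed by DBU equilibration of the unbridged lactone, where the 3,4-trans preference is the usual one, should give the trans diene lactone F2. Ring-closing metathesis (Grubbs II, CH2Cl2, 1 mM, 40 °C) should give the unsaturated ansa lactone F3, and hydrogenation (H2, Pd/C, EtOAc) comes back to the route at 14.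

Step 9. The acetylide may deprotonate C3–H in place of adding (with loss of the C3 configuration on quench), or the Boc group may migrate from the pyrrole nitrogen to the hemiketal alkoxide. The fallback acylates the acetylide with an open-chain Weinreb amide. It sets out from 14: Me3Al/MeNH(OMe)·HCl (CH2Cl2, 0 °C → rt) should open the lactone to the hydroxy Weinreb amide F4, and TESCl/imidazole should give its silyl ether F5. Addition of lithium methyl propiolate 16 (THF, −78 °C) should give the keto ynoate F6, in which the chelated adduct cannot over-add. CSA in MeOH (desilylation, lactol closure and ketalisation in one operation) comes back to the route at 18.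

Step 14. The imidoyl triflate may hydrolyse or ionise, and the free ansa pyrrole may be sulfonylated. The fallback uses a thioimidate in place of the triflate. It sets out from 22: Lawesson's reagent (THF, 50 °C) should give the spiro thiolactam F7, and MeI/K2CO3 (acetone, rt) the S-methyl thioimidate F8. Liebeskind–Srogl coupling with 6 [Pd2(dba)3, tri(2-furyl)phosphine, copper(I) thiophene-2-carboxylate, THF, 50 °C] comes back to the route at 24, which is deprotected with NaOMe/MeOH as in step 15.

**Further compounds**

F1 | step 8 | (S)-3-[1-Boc-5-(pent-4-en-1-yl)pyrrol-2-yl]-6-methyl-5,6-dihydro-2H-pyran-2-one | O=C1O[C@@H](C)CC=C1c2ccc(CCCC=C)n2C(=O)OC(C)(C)C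
F2 | step 8 | (3S,4S,6S)-4-(but-3-en-1-yl)-3-[1-Boc-5-(pent-4-en-1-yl)pyrrol-2-yl]-6-methyltetrahydro-2H-pyran-2-one | O=C1O[C@@H](C)C[C@H](CCC=C)[C@H]1c2ccc(CCCC=C)n2C(=O)OC(C)(C)C
F3 | step 8 | (3S,4S,6S) N-Boc ansa lactone with a C=C in the bridge (third/fourth carbon from C4, E/Z mixture) | O=C2O[C@@H](C)C[C@@H]1CCC=CCCCc3ccc(n3C(=O)OC(C)(C)C)[C@H]12
F4 | step 9 | ring-opened hydroxy Weinreb amide of 14 (N-methoxy-N-methylamide on C3, free (S)-carbinol) | CON(C)C(=O)[C@@H]1c2ccc(CCCCCCC[C@H]1C[C@H](C)O)n2C(=O)OC(C)(C)C
F5 | step 9 | triethylsilyl ether of F4 | CON(C)C(=O)[C@@H]1c2ccc(CCCCCCC[C@H]1C[C@H](C)O[Si](CC)(CC)CC)n2C(=O)OC(C)(C)C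
F6 | step 9 | keto ynoate (methyl 4-oxobut-2-ynoate unit on C3, TES ether) | COC(=O)C#CC(=O)[C@@H]1c2ccc(CCCCCCC[C@H]1C[C@H](C)O[Si](CC)(CC)CC)n2C(=O)OC(C)(C)C
F7 | step 14 | (2R,3S,4S,6S) spiro thiolactam (C=S in place of C=O of 22) | COC1=CC(=S)N[C@]12O[C@@H](C)C[C@@H]1CCCCCCCc3ccc([nH]3)[C@H]12
F8 | step 14 | spiro S-methyl thioimidate (3-methoxy-5-methylthio-2H-pyrrole, spiro at C2) | COC1=CC(SC)=N[C@]12O[C@@H](C)C[C@@H]1CCCCCCCc3ccc([nH]3)[C@H]12
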